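**Retrosynthetic overview** (labdane numbering throughout)
1. Late disconnections: the two allyl groups (C15 ester, C19 carbonate) and the C3 acetate; C13=C14 by Horner–Wadsworth–Emmons olefination of a C13 methyl ketone; C9–C11 by Grignard addition to a C9 enone, followed by oxidative transposition and reductive enol triflation to fix the Δ7 alkene and H-9.
2. Key disconnection: C3–C4 of ring A, by a hydride-triggered reductive aldol closure of a C3 aldehyde onto a C4 acrylonitrile; the CH2 that receives the hydride becomes CH3-18 and the nitrile carbon becomes C19.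
3. Structural feature used: C8(CH3)=C7–C6–C5, closed through C10 and C9 and carrying C4, C18 and C19 on C5, is the carvone skeleton. Ring B is therefore (S)-carvone: the isopropenyl carbons are C4, C18, C19 and the carbonyl carbon is C9; C20 and C1–C3 are attached at the α′ carbon (C10) by methylation then allylation.
4. The acceptor is a nitrile, not an ester: in the chair closure an axial ester enolate would have to hold an in-plane oxygen against CH3-20 and would end up equatorial (wrong C4 epimer), whereas the rod-like cyano group takes the axial C19 site.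
5. Ring order: ring B is present from the start (carvone); ring A closes in step 10; no further ring is formed.

Key step: step 10

Remark: centres that are erased later (the methyl-bearing carbon of 4, the C9 carbinol in 9–25, C9 in 30, C3 in 19 and 20) are drawn as the expected major epimer or left open; none bears on the target.

Step 1
Reactants: 1 (S)-(+)-carvone; 2 iodomethane
Product: 4 6-methylcarvone (epimer mixture at the new methine), via lithium enolate 3 (not isolated)
Conditions: LiN(i-Pr)2 (1.05 equiv), THF, −78 °C; then MeI, −78 → 0 °C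
Reagents that add atoms: iodomethane (2), CI
Why: Kinetic α′-deprotonation of the enone and SN2 methylation (enolate alkylation) install C20; the new methine is enolised again in step 2, so its configuration does not matter.

Step 2
Reactants: 4 6-methylcarvone; 5 allyl bromide
Product: 7 6-allyl-6-methylcarvone with allyl trans and methyl cis to the isopropenyl group, via lithium enolate 6 (not isolated)
Conditions: LiN(i-Pr)2, THF, −78 → −20 °C; then allyl bromide, DMPU, −78 °C → rt
Reagents that add atoms: allyl bromide (5), C=CCBr
Why: Enolate alkylation of the trisubstituted α′-enolate, with allyl bromide approaching the face opposite the neighbouring isopropenyl group, sets the quaternary C10 with C1–C3 trans and C20 cis to the C5 substituent.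

Step 3
Reactants: 7 6-allyl-6-methylcarvone
Product: 8 allylic chloride (isopropenyl methyl converted to CH2Cl, 1,1-disubstituted alkene retained)
Conditions: Ca(OCl)2, CO2 (solid), CH2Cl2/H2O, 0 °C
Reagents that add atoms: calcium hypochlorite, [Ca+2].[O-]Cl.[O-]Cl
Why: Ene-type allylic chlorination by hypochlorous acid selects the electron-rich 1,1-disubstituted alkene over the monosubstituted allyl group and the electron-poor enone alkene, and turns the methyl into the CH2Cl that becomes C19.

Step 4
Reactants: 8 allylic chloride
Product: 9 C9 allylic alcohol (hydroxyl cis to the C10 methyl)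
Conditions: NaBH4, CeCl3·7H2O, MeOH, −78 → −20 °C
Reagents that add atoms: none
Why: Luche 1,2-reduction masks the enone, which would otherwise be reduced in step 10; hydride is expected to enter axially, anti to the axial C20 methyl, and the carbinol centre is erased again in step 15.

Step 5
Reactants: 9 C9 allylic alcohol
Product: 10 C9 acetate
Conditions: Ac2O, pyridine, DMAP (cat.), CH2Cl2, 0 °C → rt
Reagents that add atoms: acetic anhydride, CC(=O)OC(C)=O
Why: DMAP-catalysed acylation gives an ester that is inert to 9-BBN, the periodinane, cobalt hydride and LiBH(s-Bu)3 at low temperature, and that is removed without a separate step by the aluminium hydride in step 13.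

Step 6
Reactants: 10 C9 acetate
Product: 11 2-substituted acrolein (CH2Cl oxidised to CHO)
Conditions: N-methylmorpholine N-oxide, NaI (0.2 equiv), 4 Å MS, MeCN, 40 °C
Reagents that add atoms: N-methylmorpholine N-oxide, C[N+]1([O-])CCOCC1
Why: Kornblum-type oxidation: the amine oxide displaces the allylic halide and the N-alkoxyammonium salt loses N-methylmorpholine to give the aldehyde, without touching the other alkenes or the acetate.

Step 7
Reactants: 11 2-substituted acrolein
Product: 14 2-substituted acrylonitrile, via aldoxime 12 (not isolated), via O-acetyl aldoxime 13 (not isolated)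
Conditions: NH2OH·HCl, pyridine, rt; then Ac2O, 90 °C
Reagents that add atoms: hydroxylamine hydrochloride, NO.Cl
Why: Oxime formation (1,2-addition to the aldehyde outruns conjugate addition) followed by acetylation and thermal elimination of acetic acid (oxime dehydration) gives the nitrile whose carbon becomes C19.

Step 8
Reactants: 14 2-substituted acrylonitrile
Product: 16 primary alcohol at C3, via B-alkyl-9-BBN 15 (not isolated)
Conditions: 9-BBN, THF, 0 °C → rt; then 30% H2O2, pH 7 phosphate buffer, 0 °C → rt
Reagents that add atoms: hydrogen peroxide, OO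
Why: Brown hydroboration with bulky 9-BBN selects the monosubstituted terminal alkene over the electron-poor acrylonitrile alkene and the hindered ring alkene, and neutral peroxide oxidation spares the nitrile and the acetate.

Step 9
Reactants: 16 primary alcohol at C3
Product: 17 C3 aldehyde bearing the C4 acrylonitrile and the C9 acetate
Conditions: Dess–Martin periodinane, NaHCO3, CH2Cl2, 0 °C → rt
Reagents that add atoms: none
Why: Dess–Martin oxidation gives the aldehyde under buffered, non-basic conditions that leave the acrylonitrile untouched.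

Step 10
Reactants: 17 C3 aldehyde bearing the C4 acrylonitrile and the C9 acetate
Product: 20 trans-decalin β-hydroxy nitrile (axial C19 nitrile, equatorial CH3-18, 3-OH), via cobalt keteniminate 18 (not isolated), via phenylsilyl ether 19 (not isolated)
Conditions: Co(C11H19O2)2 [Co(dpm)2, divalent cobalt, 10 mol %], PhSiH3 (slow addition), ClCH2CH2Cl, 25–40 °C, Ar; then 1 M HCl, THF, 0 °C
Reagents that add atoms: none
Why: Co(dpm)2 and PhSiH3 give a cobalt hydride that transfers hydrogen to the unsubstituted CH2 terminus of the acrylonitrile (this carbon becomes CH3-18); the resulting cobalt keteniminate adds through C4 to the tethered C3 aldehyde, and silyl transfer to the alkoxide returns the hydride. The closest known reaction type is the cobalt/phenylsilane reductive aldol coupling of α,β-unsaturated nitriles with aldehydes and its intramolecular form, the aldol cycloreduction of aldehyde enones. Ring A closes in the 6-(enolexo)-exo-trig mode through a chair, and because C1 and C4 are trans on ring B (set in step 2) only the trans-decalin can form. At C4 the rod-shaped C≡N takes the axial site syn to CH3-20 and CH3-18 the equatorial site, since an axial CH3-18 would be 1,3-diaxial to CH3-20; an ester enolate would instead have to push an in-plane oxygen against CH3-20 to be axial and would end up equatorial. The C3 carbinol is expected equatorial (aldehyde oxygen pointing outward in the chair) but is not relied on, because C3 is oxidised in step 11. The step needs hydrometalation of the acrylonitrile in preference to aldehyde hydrosilylation or reaction at the ring alkene; the substrate secures this by offering the electron-poor, unhindered 1,1-disubstituted alkene as the only acceptor (the enone is masked as the C9 acetate) with the aldehyde held for a six-membered closure, and slow silane addition limits plain reduction.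

Step 11
Reactants: 20 trans-decalin β-hydroxy nitrile
Product: 21 3-oxo nitrile
Conditions: Dess–Martin periodinane, NaHCO3, CH2Cl2, rt
Reagents that add atoms: none
Why: Dess–Martin oxidation gives an α-cyano ketone that cannot enolise towards the quaternary C4, so C4 is kept and any C3 epimers from step 10 converge.

Step 12
Reactants: 21 3-oxo nitrile
Product: 22 axial 3-hydroxy nitrile
Conditions: LiBH(s-Bu)3, THF, −78 °C; aq. NH4Cl
Reagents that add atoms: none
Why: Reduction with the bulky trialkylborohydride: the axial hydrogens at C1 and C5 block the axial trajectory, so hydride attacks equatorially and gives the axial 3-hydroxyl of the target, while nitrile and acetate survive at −78 °C.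

Step 13
Reactants: 22 axial 3-hydroxy nitrile
Product: 24 3-hydroxy C19 aldehyde with free C9 hydroxyl, via aluminium aldimine 23 (not isolated)
Conditions: i-Bu2AlH (6 equiv), toluene, −78 → 0 °C; MeOH, then 1 M HCl, THF, 0 °C
Reagents that add atoms: water, O
Why: Partial reduction of the nitrile with diisobutylaluminium hydride stops at the N-aluminio aldimine, which acid hydrolyses to the C19 aldehyde, and the same reagent cleaves the C9 acetate reductively.

Step 14
Reactants: 24 3-hydroxy C19 aldehyde with free C9 hydroxyl
Product: 25 3,9,19-triol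
Conditions: NaBH4, MeOH, 0 °C
Reagents that add atoms: none
Why: Borohydride reduction of the neopentyl aldehyde gives the C19 primary alcohol; it is run at once on crude 24 because a β-hydroxy aldehyde with a quaternary α-carbon can undergo retro-aldol cleavage under base.

Step 15
Reactants: 25 3,9,19-triol
Product: 26 3,19-dihydroxy 7-en-9-one
Conditions: MnO2, CH2Cl2, rt
Reagents that add atoms: none
Why: Allylic oxidation with MnO2 regenerates the C9 enone and leaves the saturated secondary and primary hydroxyls alone.

Step 16
Reactants: 26 3,19-dihydroxy 7-en-9-one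
Product: 27 3,19-bis(tert-butyldimethylsilyl) ether of the enone
Conditions: TBSOTf, 2,6-lutidine, CH2Cl2, −78 → 0 °C
Reagents that add atoms: tert-butyldimethylsilyl triflate, CC(C)(C)[Si](C)(C)OS(=O)(=O)C(F)(F)F
Why: Silyl triflate silylation protects both the hindered axial 3-hydroxyl and the neopentyl 19-hydroxyl for the organometallic, chromium and dissolving-metal steps, and the weak base does not enolise the enone.

Step 17
Reactants: 27 3,19-bis(tert-butyldimethylsilyl) ether of the enone; 28 2-(2-bromoethyl)-2-methyl-1,3-dioxolane
Product: 30 C9 tertiary allylic alcohol carrying the ketal side chain, via Grignard reagent 29 (not isolated)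
Conditions: 28, Mg, THF, 25 °C; CeCl3 (anhydrous), THF, −78 °C; then 27, −78 → 0 °C; aq. NH4Cl
Reagents that add atoms: 2-(2-bromoethyl)-2-methyl-1,3-dioxolane (28), CC1(CCBr)OCCO1
Why: Grignard 1,2-addition promoted by CeCl3 (organocerium conditions suppress β-hydride reduction at the neopentyl C9 ketone) attaches C11–C13 with C16 and the masked C13 ketone; the new carbinol centre is erased in step 18.

Step 18
Reactants: 30 C9 tertiary allylic alcohol carrying the ketal side chain
Product: 31 8-en-7-one with the side chain on C9
Conditions: [C5H5NH][CrO3Cl] (pyridinium chlorochromate), NaOAc, 4 Å MS, CH2Cl2, rt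
Reagents that add atoms: pyridinium chlorochromate, [O-][Cr](=O)(=O)Cl.c1cc[nH+]cc1
Why: Babler–Dauben oxidative transposition: the chromate ester of the tertiary allylic alcohol undergoes a [3,3] shift to C7 and is oxidised there, moving the oxygen to C7 and the alkene to C8=C9.

Step 19
Reactants: 31 8-en-7-one with the side chain on C9
Product: 33 Δ7 enol triflate (OTf on C7) with H-9 set, via lithium enolate 32 (not isolated)
Conditions: Li, NH3(l)/THF, t-BuOH (1 equiv), −78 °C; isoprene; evaporate NH3; PhNTf2, THF, −78 °C → rt
Reagents that add atoms: N-phenylbis(trifluoromethanesulfonimide), O=S(=O)(N(c1ccccc1)S(=O)(=O)C(F)(F)F)C(F)(F)F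
Why: Dissolving-metal (Birch-type) enone reduction protonates the β-carbon C9 axially, on the face opposite the axial C20 methyl, so the side chain becomes equatorial as in the target, and it leaves the C7–C8 lithium enolate regiospecifically for trapping as the enol triflate.

Step 20
Reactants: 33 Δ7 enol triflate
Product: 34 Δ7 alkene with the C13 ethylene ketal
Conditions: Pd(OAc)2, PPh3, HCO2H, n-Bu3N, DMF, 60 °C
Reagents that add atoms: none
Why: Palladium-catalysed formate reduction of the enol triflate (oxidative addition, decarboxylation of formate, reductive elimination) replaces OTf by H without moving the double bond.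

Step 21
Reactants: 34 Δ7 alkene with the C13 ethylene ketal
Product: 35 C13 methyl ketone
Conditions: pyridinium p-toluenesulfonate, acetone/H2O, 50 °C
Reagents that add atoms: water, O
Why: Mild acid-catalysed ketal hydrolysis releases the methyl ketone; the hindered silyl ethers and the trisubstituted alkene tolerate the weak acid.

Step 22
Reactants: 35 C13 methyl ketone; 36 allyl diethylphosphonoacetate
Product: 38 allyl (13E)-enoate 3,19-bis-silyl ether, via sodium phosphonate 37 (not isolated)
Conditions: 36, NaH, THF, 0 °C; then 35, 0 → 50 °C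
Reagents that add atoms: allyl diethylphosphonoacetate (36), CCOP(=O)(OCC)CC(=O)OCC=C
Why: Horner–Wadsworth–Emmons olefination forms C13=C14 and brings in C14–C15 as the allyl ester; the (E) isomer (chain trans to the ester) is expected to predominate and the minor (Z) isomer is to be removed by chromatography.

Step 23
Reactants: 38 allyl (13E)-enoate 3,19-bis-silyl ether
Product: 39 allyl (13E)-enoate 3,19-diol
Conditions: HF·pyridine, pyridine, THF, 0 °C → rt
Reagents that add atoms: none
Why: Fluoride-mediated desilylation under buffered conditions frees both hydroxyls without hydrolysing the allyl ester or isomerising either alkene.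

Step 24
Reactants: 39 allyl (13E)-enoate 3,19-diol
Product: 40 19-O-allyloxycarbonyl derivative
Conditions: allyl chloroformate, pyridine, CH2Cl2, −20 → 0 °C
Reagents that add atoms: allyl chloroformate, C=CCOC(Cl)=O
Why: Chemoselective acylation: the primary 19-hydroxyl reacts with the chloroformate much faster than the axial secondary 3-hydroxyl next to the quaternary C4.

Step 25
Reactants: 40 19-O-allyloxycarbonyl derivative
Product: 41 3-O-acetyl 19-O-allyloxycarbonyl allyl ester
Conditions: Ac2O, DMAP, Et3N, CH2Cl2, rt
Reagents that add atoms: acetic anhydride, CC(=O)OC(C)=O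
Why: DMAP-catalysed acetylation of the remaining hindered axial 3-hydroxyl; O-3 and C19 are anti across C3–C4, so the acetyl group cannot migrate to O-19 afterwards.

Step 26
Reactants: 41 3-O-acetyl 19-O-allyloxycarbonyl allyl ester
Product: 42 CNP0129162.1
Conditions: Pd(PPh3)4 (5 mol %), morpholine, THF, rt; then aq. citric acid
Reagents that add atoms: none
Why: Tsuji–Trost deallylation: zerovalent palladium ionises both the allyl ester and the allyl carbonate to π-allyl complexes that morpholine captures, releasing the C15 acid and (after loss of CO2) the 19-hydroxyl in one step while the acetate is untouched.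

**Compound list**
1 | (S)-(+)-carvone | O=C1C[C@H](CC=C1C)C(C)=C | starting material
2 | iodomethane | CI | starting material
3 | lithium α′-enolate of carvone | [Li]OC1=C[C@H](CC=C1C)C(C)=C | intermediate
4 | 6-methylcarvone (epimer mixture at the methyl-bearing carbon) | CC1[C@H](CC=C(C)C1=O)C(C)=C | intermediate
5 | allyl bromide | C=CCBr | starting material
6 | lithium α′-enolate of 6-methylcarvone | [Li]OC1=C(C)[C@H](CC=C1C)C(C)=C | intermediate
7 | 6-allyl-6-methylcarvone, allyl trans and methyl cis to isopropenyl (quaternary carbon = C10) | C=CC[C@]1(C)[C@H](CC=C(C)C1=O)C(C)=C | intermediate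
8 | allylic chloride: 7 with 3-chloroprop-1-en-2-yl in place of isopropenyl | C=CC[C@]1(C)[C@H](CC=C(C)C1=O)C(=C)CCl | intermediate
9 | C9 allylic alcohol of 8 (hydroxyl cis to the C10 methyl) | C=CC[C@]1(C)[C@H](CC=C(C)[C@H]1O)C(=C)CCl | intermediate
10 | C9 acetate of 9 | C=CC[C@]1(C)[C@H](CC=C(C)[C@H]1OC(C)=O)C(=C)CCl | intermediate
11 | 2-substituted acrolein | C=CC[C@]1(C)[C@H](CC=C(C)[C@H]1OC(C)=O)C(=C)C=O | intermediate
12 | aldoxime of 11 | C=CC[C@]1(C)[C@H](CC=C(C)[C@H]1OC(C)=O)C(=C)C=NO | intermediate
13 | O-acetyl aldoxime of 11 | C=CC[C@]1(C)[C@H](CC=C(C)[C@H]1OC(C)=O)C(=C)C=NOC(C)=O | intermediate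
14 | 2-substituted acrylonitrile (nitrile carbon = C19) | C=CC[C@]1(C)[C@H](CC=C(C)[C@H]1OC(C)=O)C(=C)C#N | intermediate
15 | B-alkyl-9-borabicyclo[3.3.1]nonane from 14 | B1(CCC[C@]3(C)[C@H](CC=C(C)[C@H]3OC(C)=O)C(=C)C#N)C2CCCC1CCC2 | intermediate
16 | primary alcohol at C3 | OCCC[C@]1(C)[C@H](CC=C(C)[C@H]1OC(C)=O)C(=C)C#N | intermediate
17 | C3 aldehyde with C4 acrylonitrile and C9 acetate (key-step precursor) | O=CCC[C@]1(C)[C@H](CC=C(C)[C@H]1OC(C)=O)C(=C)C#N | intermediate
18 | cobalt keteniminate at C4/C19 (dpm ligands on cobalt not drawn) | O=CCC[C@]1(C)[C@H](CC=C(C)[C@H]1OC(C)=O)C(C)=C=N[Co] | intermediate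
19 | O-phenylsilyl ether of 20 | c1ccccc1[SiH2]O[C@@H]2CC[C@]3(C)[C@H](CC=C(C)[C@H]3OC(C)=O)[C@]2(C)C#N | intermediate
20 | trans-decalin β-hydroxy nitrile: axial C19 nitrile syn to C20, equatorial CH3-18, equatorial 3-OH, C9 acetate, Δ7 (key-step product) | O[C@@H]1CC[C@]2(C)[C@H](CC=C(C)[C@H]2OC(C)=O)[C@]1(C)C#N | intermediate
21 | 3-oxo nitrile | O=C1CC[C@]2(C)[C@H](CC=C(C)[C@H]2OC(C)=O)[C@]1(C)C#N | intermediate
22 | axial 3-hydroxy nitrile | O[C@H]1CC[C@]2(C)[C@H](CC=C(C)[C@H]2OC(C)=O)[C@]1(C)C#N | intermediate
23 | N-diisobutylaluminio C19 aldimine (hydroxyls drawn free) | O[C@H]1CC[C@]2(C)[C@H](CC=C(C)[C@H]2O)[C@]1(C)C=N[Al](CC(C)C)CC(C)C | intermediate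
24 | 3-hydroxy C19 aldehyde with free C9 hydroxyl | O[C@H]1CC[C@]2(C)[C@H](CC=C(C)[C@H]2O)[C@]1(C)C=O | intermediate
25 | 3,9,19-triol | O[C@H]1CC[C@]2(C)[C@H](CC=C(C)[C@H]2O)[C@]1(C)CO | intermediate
26 | 3,19-dihydroxy 7-en-9-one | O[C@H]1CC[C@]2(C)[C@H](CC=C(C)C2=O)[C@]1(C)CO | intermediate
27 | 3,19-bis(tert-butyldimethylsilyl) ether of 26 | CC(C)(C)[Si](C)(C)O[C@H]1CC[C@]2(C)[C@H](CC=C(C)C2=O)[C@]1(C)CO[Si](C)(C)C(C)(C)C | intermediate
28 | 2-(2-bromoethyl)-2-methyl-1,3-dioxolane | CC1(CCBr)OCCO1 | starting material
29 | 2-(2-methyl-1,3-dioxolan-2-yl)ethylmagnesium bromide | CC1(CC[Mg]Br)OCCO1 | intermediate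
30 | C9 tertiary allylic alcohol with ketal side chain (C9 configuration open) | CC(C)(C)[Si](C)(C)O[C@H]1CC[C@]2(C)[C@H](CC=C(C)C2(O)CCC3(C)OCCO3)[C@]1(C)CO[Si](C)(C)C(C)(C)C | intermediate
31 | 8-en-7-one with the side chain on C9 | CC(C)(C)[Si](C)(C)O[C@H]1CC[C@]2(C)[C@H](CC(=O)C(C)=C2CCC3(C)OCCO3)[C@]1(C)CO[Si](C)(C)C(C)(C)C | intermediate
32 | lithium C7–C8 enolate with H-9 set | CC(C)(C)[Si](C)(C)O[C@H]1CC[C@]2(C)[C@H](CC(O[Li])=C(C)[C@H]2CCC3(C)OCCO3)[C@]1(C)CO[Si](C)(C)C(C)(C)C | intermediate
33 | Δ7 enol triflate (OTf on C7) | CC(C)(C)[Si](C)(C)O[C@H]1CC[C@]2(C)[C@H](CC(OS(=O)(=O)C(F)(F)F)=C(C)[C@H]2CCC3(C)OCCO3)[C@]1(C)CO[Si](C)(C)C(C)(C)C | intermediate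
34 | Δ7 alkene with C13 ethylene ketal | CC(C)(C)[Si](C)(C)O[C@H]1CC[C@]2(C)[C@H](CC=C(C)[C@H]2CCC3(C)OCCO3)[C@]1(C)CO[Si](C)(C)C(C)(C)C | intermediate
35 | C13 methyl ketone | CC(C)(C)[Si](C)(C)O[C@H]1CC[C@]2(C)[C@H](CC=C(C)[C@H]2CCC(C)=O)[C@]1(C)CO[Si](C)(C)C(C)(C)C | intermediate
36 | allyl diethylphosphonoacetate | CCOP(=O)(OCC)CC(=O)OCC=C | starting material
37 | sodium salt of 36 | CCOP(=O)(OCC)[CH-]C(=O)OCC=C.[Na+] | intermediate
38 | allyl (13E)-enoate, 3,19-bis-TBS ether | CC(C)(C)[Si](C)(C)O[C@H]1CC[C@]2(C)[C@H](CC=C(C)[C@H]2CC/C(C)=C/C(=O)OCC=C)[C@]1(C)CO[Si](C)(C)C(C)(C)C | intermediate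
39 | allyl (13E)-enoate 3,19-diol | O[C@H]1CC[C@]2(C)[C@H](CC=C(C)[C@H]2CC/C(C)=C/C(=O)OCC=C)[C@]1(C)CO | intermediate
40 | 19-O-allyloxycarbonyl derivative of 39 | O[C@H]1CC[C@]2(C)[C@H](CC=C(C)[C@H]2CC/C(C)=C/C(=O)OCC=C)[C@]1(C)COC(=O)OCC=C | intermediate
41 | 3-O-acetyl 19-O-allyloxycarbonyl allyl ester | CC(=O)O[C@H]1CC[C@]2(C)[C@H](CC=C(C)[C@H]2CC/C(C)=C/C(=O)OCC=C)[C@]1(C)COC(=O)OCC=C | intermediate
42 | CNP0129162.1 | CC(=O)O[C@H]1CC[C@]2(C)[C@H](CC=C(C)[C@H]2CC/C(C)=C/C(=O)O)[C@]1(C)CO | target

Total steps: 26. Longest linear sequence: 26 steps (1 → 42); 2, 5, 28 and 36 are bought.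

**Steps most likely to fail**

Step 10. The cobalt keteniminate may be quenched before it closes (plain reduction of the acrylonitrile), the aldehyde may be hydrosilylated, or the closure may show too little face selectivity at C4. The fallback sets out from 17 and returns at 20. Lithium thiophenolate (PhSH, n-BuLi, THF, −78 → −20 °C) adds in the conjugate sense to the acrylonitrile and the lithiated nitrile closes on the aldehyde through the same chair (thiolate-triggered Michael–aldol tandem), giving the 18-phenylthio hydroxy nitrile F1. Raney nickel (EtOH, rt) then cleaves the C–S bond, turning CH2SPh into CH3-18 and giving 20.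

Step 17. Addition to the neopentyl C9 carbonyl may be outrun by β-hydride transfer from the Grignard reagent, or may stall. The fallback sets out from 27 and returns at 30. The lithium acetylide of 2-ethynyl-2-methyl-1,3-dioxolane (CC1(C#C)OCCO1; n-BuLi, THF, −78 → 0 °C), a slender sp nucleophile, adds to the ketone to give the propargylic alcohol F2. Hydrogenation over Pd on carbon (H2, 1 atm, EtOAc) saturates the alkyne, leaving the hindered trisubstituted Δ7 alkene, and gives 30.

Step 22. The olefination may give poor control of the C13=C14 geometry, with loss of material to the (Z) isomer. The fallback sets out from 35 and returns at 38. LiN(i-Pr)2 (THF, −78 °C) and ClP(O)(OEt)2 give the kinetic enol phosphate F3, which further LiN(i-Pr)2 eliminates to the terminal alkyne F4. Negishi carboalumination (Me3Al, Cp2ZrCl2, CH2Cl2) adds methyl and aluminium syn across the alkyne, and acylation of the alkenylalane with allyl chloroformate proceeds with retention, giving 38 as the (E) isomer only.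

**Further compounds**
F1 | step 10 | 18-phenylthio analogue of 20 (CH2SPh in place of CH3-18) | O[C@@H]1CC[C@]2(C)[C@H](CC=C(C)[C@H]2OC(C)=O)[C@]1(CSc3ccccc3)C#N
F2 | step 17 | C9 propargylic tertiary alcohol (11-yne analogue of 30) | CC(C)(C)[Si](C)(C)O[C@H]1CC[C@]2(C)[C@H](CC=C(C)C2(O)C#CC3(C)OCCO3)[C@]1(C)CO[Si](C)(C)C(C)(C)C
F3 | step 22 | diethyl enol phosphate of ketone 35 (terminal enol) | CC(C)(C)[Si](C)(C)O[C@H]1CC[C@]2(C)[C@H](CC=C(C)[C@H]2CCC(=C)OP(=O)(OCC)OCC)[C@]1(C)CO[Si](C)(C)C(C)(C)C
F4 | step 22 | terminal alkyne from 35 | CC(C)(C)[Si](C)(C)O[C@H]1CC[C@]2(C)[C@H](CC=C(C)[C@H]2CCC#C)[C@]1(C)CO[Si](C)(C)C(C)(C)C
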